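**Strategy.** The 1,2-dioxane (ring atoms O1, O2, C3, C4, C5, C6; acid numbering, O1 on C6) is cut into O1–O2–C3 and C4–C5–C6. One chiral-acid-catalysed operation joins the peroxycarbenium ion of an ozonolysis-derived hydroperoxy acetal to a cross-conjugated trienylmethylsilane: the ε-carbon C4 attacks C3, silicon leaves, the acid protonates C5 and the resulting C6 cation, allylic to C7=C8 and to a vinyl group that later becomes the C6 ethyl group, is trapped by O1. The step exploits the tertiary allylic peroxide carbon C6 and the fact that the hydroperoxide proton can end up on C5. Its precursors are acyclic and carry no ring stereocentre.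

Key step: step 10

Assumption: the sense of asymmetric induction of the ligand in step 1 is assigned by analogy with closely related substrates; should it be reversed, the antipodal ligand is used. The enantiomer of the acid in step 10 is chosen by trial.

Step 1
Reactants: 1 (E)-pent-2-enal
Product: 2 (3R,4E)-hept-4-en-3-ol
Conditions: Et2Zn, (2R)-3-exo-morpholinoisoborneol [(+)-MIB, 4 mol %], hexane/toluene, 0 °C; aq NH4Cl
Reagents that add atoms: diethylzinc (CC[Zn]CC)
Why: Amino-alcohol-catalysed 1,2-addition of a dialkylzinc to an enal, in which the chiral zinc aminoalkoxide delivers ethyl to one carbonyl face and should set the carbinol centre as R.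

Step 2
Reactants: 2 (3R,4E)-hept-4-en-3-ol
Product: 3 ethyl (3R,4E)-3-ethylhept-4-enoate
Conditions: MeC(OEt)3, EtCO2H (cat.), 140 °C, EtOH distilled off
Reagents that add atoms: triethyl orthoacetate (CCOC(C)(OCC)OCC)
Why: Johnson–Claisen rearrangement through a chair with the carbinol ethyl group equatorial should transfer the C–O chirality suprafacially to the new C–C stereocentre (C10 of the target, R) and give the E alkene.

Step 3
Reactants: 3 ethyl (3R,4E)-3-ethylhept-4-enoate
Product: 4 (3R,4E)-3-ethylhept-4-enal
Conditions: i-Bu2AlH, CH2Cl2, −78 °C; aq potassium sodium tartrate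
Reagents that add atoms: none
Why: Partial ester reduction, in which the aluminium hemiacetal survives at −78 °C and collapses to the aldehyde only on work-up; the stereocentre is β to the carbonyl and cannot epimerise.

Step 4
Reactants: 4 (3R,4E)-3-ethylhept-4-enal
Product: 5 (4R,5E)-4-ethyloct-5-en-1-yne
Conditions: MeC(O)C(N2)P(O)(OMe)2, K2CO3, MeOH, 0 °C → rt
Reagents that add atoms: dimethyl (1-diazo-2-oxopropyl)phosphonate (CC(=O)C(=[N+]=[N-])P(=O)(OC)OC)
Why: Ohira–Bestmann homologation (Seyferth–Gilbert type), in which the diazophosphonate anion olefinates the aldehyde and the alkylidene carbene gives the terminal alkyne by 1,2-hydrogen shift under base too mild to touch the remote stereocentre.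

Step 5
Reactants: 6 (E)-pent-2-enoic acid
Product: 7 (E)-pent-2-enoyl chloride
Conditions: (COCl)2, DMF (cat.), CH2Cl2, 0 °C → rt
Reagents that add atoms: oxalyl chloride (O=C(Cl)C(=O)Cl)
Why: Acyl chloride formation through the Vilsmeier-type chloroiminium catalyst, which leaves the E alkene unchanged.

Step 6
Reactants: 5 (4R,5E)-4-ethyloct-5-en-1-yne, 7 (E)-pent-2-enoyl chloride
Product: 9 (3E,6E,9R,10E)-7,9-diethyltrideca-3,6,10-trien-5-one, via alkenylcopper 8 (not isolated)
Conditions: EtMgBr, CuBr·SMe2, Et2O/Me2S, −45 → −25 °C; then 7, Pd(PPh3)4 (3 mol %), THF, −25 → 0 °C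
Reagents that add atoms: ethylmagnesium bromide (CC[Mg]Br)
Why: syn-Carbocupration of the terminal alkyne puts ethyl on the internal carbon and copper on the terminus cis to it, and palladium-catalysed acylation with retention should fix the E trisubstituted alkene that becomes C7=C8.

Step 7
Reactants: 10 methyltriphenylphosphonium bromide, 11 (iodomethyl)trimethylsilane
Product: 13 [2-(trimethylsilyl)ethyl]triphenylphosphonium iodide, via methylenetriphenylphosphorane 12 (not isolated)
Conditions: n-BuLi, THF, 0 °C; then 11, rt
Reagents that add atoms: none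
Why: C-alkylation of the unstabilised ylide by the primary iodide should give the β-silyl phosphonium salt.

Step 8
Reactants: 9 (3E,6E,9R,10E)-7,9-diethyltrideca-3,6,10-trien-5-one, 13 [2-(trimethylsilyl)ethyl]triphenylphosphonium iodide
Product: 15 trimethyl{(4E)-3-[(1E,4R,5E)-2,4-diethylocta-1,5-dien-1-yl]hepta-2,4-dien-1-yl}silane (2E/2Z mixture), via phosphorus ylide 14 (not isolated)
Conditions: n-BuLi, THF, −78 → 0 °C; then 9, −78 °C → rt
Reagents that add atoms: none
Why: Wittig olefination of the ketone by 1,2-addition of the unstabilised β-silyl ylide should install the allylsilane; the geometry of the new alkene is irrelevant because that carbon becomes sp3 C6.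

Step 9
Reactants: 16 dimethyl (E)-hex-3-enedioate
Product: 18 methyl 3-hydroperoxy-3-methoxypropanoate (racemic), via carbonyl oxide 17 (not isolated)
Conditions: O3, CH2Cl2/MeOH, −78 °C; N2 purge
Reagents that add atoms: ozone (O=[O+][O-]); methanol (CO)
Why: Ozonolysis with Criegee fragmentation of the symmetrical alkene gives one aldehyde and one carbonyl oxide, which methanol traps as the α-methoxy hydroperoxide, the symmetry removing any regiochemical ambiguity.

Step 10
Reactants: 15 trimethyl{(4E)-3-[(1E,4R,5E)-2,4-diethylocta-1,5-dien-1-yl]hepta-2,4-dien-1-yl}silane, 18 methyl 3-hydroperoxy-3-methoxypropanoate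
Product: 20 methyl 2-[(3R,4R,6R)-6-[(1E,4R,5E)-2,4-diethylocta-1,5-dien-1-yl]-6-ethenyl-4-ethyl-1,2-dioxan-3-yl]acetate, via hydroperoxy triene 19 (not isolated)
Conditions: chiral 3,3'-bis[3,5-bis(trifluoromethyl)phenyl]-1,1'-binaphthalene-2,2'-disulfonimide (5 mol %, the enantiomer that gives 20), toluene/CH2Cl2, −78 → −40 °C; Et3N quench
Reagents that add atoms: none
Why: Proposed new method: the acid (and the silyl disulfonimide it forms with 15) ionises acetal 18 to a peroxycarbenium ion paired with the chiral anion, and this cation is attacked by C4, the ε-terminus of the pentadienylsilane unit of 15, with loss of Me3Si (vinylogous Hosomi–Sakurai reaction, C3–C4 formed, triene 19); the acid then protonates C5 of 19 and the bis-allylic C6 cation is trapped by the terminal peroxide oxygen O1 (O1–C6 formed), silyl group and proton being passed on so that the acid turns over. The closest known reactions are the Lewis-acid allylation of peroxycarbenium ions from peroxyacetals with allylsilanes, the annulation of such ions with alkenes to 1,2-dioxolanes in which the peroxide oxygen traps the carbocation, the ε-selective reaction of pentadienylsilanes with acetals and the disulfonimide-catalysed enantioselective Hosomi–Sakurai reaction, but none of them joins these events or uses a chiral anion on a peroxycarbenium ion. The only ring, the 1,2-dioxane, is closed by 6-exo-trig attack of O1 on the C6 terminus of the allyl cation through a chair. C3 is controlled by the chiral anion, which blocks one face of the peroxycarbenium ion; C4 by the open antiperiplanar transition state of the E-configured C4=C5 terminus, which puts O2 and the C4 ethyl group syn and so cis on the ring; C6 by A(1,3) strain in the cation, which turns the fully substituted C8 away from C5 so that the alkenyl arm shows only H7 to the ring and goes axial while the vinyl group goes equatorial, cis to the equatorial C4 ethyl group. The step needs chemoselectivity for the silyl-terminated triene over the isolated C11=C12 alkene (secured by the far higher nucleophilicity of the pentadienylsilane), attack at C4 and not at C6 or C8 (both fully substituted), protonation at C5 (it alone gives the bis-allylic cation) and six- over eight-membered closure (O1 reaches C6 through a chair, C8 and the vinyl terminus only through medium rings).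

Step 11
Reactants: 20 methyl 2-[(3R,4R,6R)-6-[(1E,4R,5E)-2,4-diethylocta-1,5-dien-1-yl]-6-ethenyl-4-ethyl-1,2-dioxan-3-yl]acetate
Product: 21 methyl 2-[(3R,4R,6S)-6-[(1E,4R,5E)-2,4-diethylocta-1,5-dien-1-yl]-4,6-diethyl-1,2-dioxan-3-yl]acetate
Conditions: KO2CN=NCO2K, AcOH, MeOH/CH2Cl2, 0 °C → rt, added in portions
Reagents that add atoms: none
Why: Diimide reduction transfers H2 by a concerted syn pathway that does not touch the O–O bond and should react fastest with the monosubstituted vinyl group, leaving the trisubstituted C7=C8 and the 1,2-disubstituted C11=C12 alkenes; no stereocentre is touched (the C6 descriptor changes only because ethyl ranks below C5).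

Step 12
Reactants: 21 methyl 2-[(3R,4R,6S)-6-[(1E,4R,5E)-2,4-diethylocta-1,5-dien-1-yl]-4,6-diethyl-1,2-dioxan-3-yl]acetate
Product: 22 2-[(3R,4R,6S)-6-[(1E,4R,5E)-2,4-diethylocta-1,5-dien-1-yl]-4,6-diethyl-1,2-dioxan-3-yl]acetic acid (CNP0398571.7)
Conditions: LiOH, THF/H2O, 0 °C; 1 M HCl to pH 3
Reagents that add atoms: lithium hydroxide ([Li+].[OH-])
Why: Saponification at 0 °C should cleave the methyl ester faster than base can open the β-peroxy ester by elimination, so the dialkyl peroxide and all four stereocentres are kept.

**Compound list**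

1 | (E)-pent-2-enal | CC/C=C/C=O | starting material
2 | (3R,4E)-hept-4-en-3-ol | CC[C@@H](O)/C=C/CC | intermediate
3 | ethyl (3R,4E)-3-ethylhept-4-enoate | CCOC(=O)C[C@@H](CC)/C=C/CC | intermediate
4 | (3R,4E)-3-ethylhept-4-enal | O=CC[C@@H](CC)/C=C/CC | intermediate
5 | (4R,5E)-4-ethyloct-5-en-1-yne | C#CC[C@@H](CC)/C=C/CC | intermediate
6 | (E)-pent-2-enoic acid | CC/C=C/C(=O)O | starting material
7 | (E)-pent-2-enoyl chloride | CC/C=C/C(=O)Cl | intermediate
8 | [(1E,4R,5E)-2,4-diethylocta-1,5-dien-1-yl]copper (MgBr2 complex, not isolated) | [Cu]/C=C(/C[C@@H](CC)/C=C/CC)CC | intermediate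
9 | (3E,6E,9R,10E)-7,9-diethyltrideca-3,6,10-trien-5-one | CC/C=C/C(=O)/C=C(/C[C@@H](CC)/C=C/CC)CC | intermediate
10 | methyltriphenylphosphonium bromide | C[P+](c1ccccc1)(c1ccccc1)c1ccccc1.[Br-] | starting material
11 | (iodomethyl)trimethylsilane | C[Si](C)(C)CI | starting material
12 | methylenetriphenylphosphorane (not isolated) | C=P(c1ccccc1)(c1ccccc1)c1ccccc1 | intermediate
13 | [2-(trimethylsilyl)ethyl]triphenylphosphonium iodide | C[Si](C)(C)CC[P+](c1ccccc1)(c1ccccc1)c1ccccc1.[I-] | intermediate
14 | [2-(trimethylsilyl)ethylidene]triphenylphosphorane (not isolated) | C[Si](C)(C)CC=P(c1ccccc1)(c1ccccc1)c1ccccc1 | intermediate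
15 | trimethyl{(4E)-3-[(1E,4R,5E)-2,4-diethylocta-1,5-dien-1-yl]hepta-2,4-dien-1-yl}silane (2E/2Z mixture) | C[Si](C)(C)CC=C(/C=C/CC)\C=C(\C[C@@H](CC)/C=C/CC)CC | intermediate
16 | dimethyl (E)-hex-3-enedioate | COC(=O)C/C=C/CC(=O)OC | starting material
17 | methyl 3-oxopropanoate O-oxide (carbonyl oxide, not isolated) | COC(=O)CC=[O+][O-] | intermediate
18 | methyl 3-hydroperoxy-3-methoxypropanoate (racemic) | COC(=O)CC(OC)OO | intermediate
19 | methyl (3R,4R,7E,10R,11E)-6-ethenyl-4,8,10-triethyl-3-hydroperoxytetradeca-5,7,11-trienoate (5E/5Z mixture, not isolated) | C=CC(/C=C(/C[C@@H](CC)/C=C/CC)CC)=C[C@@H](CC)[C@@H](CC(=O)OC)OO | intermediate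
20 | methyl 2-[(3R,4R,6R)-6-[(1E,4R,5E)-2,4-diethylocta-1,5-dien-1-yl]-6-ethenyl-4-ethyl-1,2-dioxan-3-yl]acetate | CC/C=C/[C@H](CC)C/C(=C/[C@]1(C=C)C[C@@H](CC)[C@@H](CC(=O)OC)OO1)CC | intermediate
21 | methyl 2-[(3R,4R,6S)-6-[(1E,4R,5E)-2,4-diethylocta-1,5-dien-1-yl]-4,6-diethyl-1,2-dioxan-3-yl]acetate | CC/C=C/[C@H](CC)C/C(=C/[C@]1(CC)C[C@@H](CC)[C@@H](CC(=O)OC)OO1)CC | intermediate
22 | 2-[(3R,4R,6S)-6-[(1E,4R,5E)-2,4-diethylocta-1,5-dien-1-yl]-4,6-diethyl-1,2-dioxan-3-yl]acetic acid | CC/C=C/[C@H](CC)C/C(=C/[C@]1(CC)C[C@@H](CC)[C@@H](CC(=O)O)OO1)CC | target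

**Count and risks**

Total steps: 12. Longest linear sequence: 9 steps (1, 2, 3, 4, 6, 8, 10, 11, 12).

The three steps most likely to fail:

First, step 10, the step that carries the new-method label. The chiral anion may fail to differentiate the two faces of the acyclic peroxycarbenium ion. Acid-induced heterolysis of the hydroperoxide, or re-ionisation of the bis-allylic C6–O1 bond, may also outrun clean ring closure. The fallback uses known chemistry, sets out from 18 and 15 and comes back at 20. Acetal 18 is silylated (Et3SiOTf, 2,6-lutidine, CH2Cl2, −78 °C) to methyl 3-methoxy-3-(triethylsilylperoxy)propanoate F1. Me3SiOTf (CH2Cl2, −78 °C) then brings about the established allylsilane addition of 15 to the peroxycarbenium ion of F1. This should give methyl (3R,4R,7E,10R,11E)-6-ethenyl-4,8,10-triethyl-3-(triethylsilylperoxy)tetradeca-5,7,11-trienoate F2 together with its (3S,4S) isomer, which is a diastereomer through C10 and would be removed by preparative HPLC. Bu4NF/AcOH (THF, 0 °C) frees hydroperoxide 19. Cycloperoxymercuration (Hg(OAc)2, HClO4 cat., CH2Cl2, 0 °C; Markovnikov, oxygen to C6) closes it to methyl 2-[5-(acetoxymercurio)-6-[(1E,4R,5E)-2,4-diethylocta-1,5-dien-1-yl]-6-ethenyl-4-ethyl-1,2-dioxan-3-yl]acetate F3 (C3, C4 and C6 as in 20). NaBH4/NaOH (0 °C) replaces mercury by hydrogen to give 20.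

Second, step 8. The ylide may add in conjugate fashion to the unhindered enone arm, or enolise the ketone, instead of olefinating the carbonyl group. The fallback sets out from 9 and comes back at 15. CH2=CHMgBr with CeCl3 (THF, −78 °C) adds 1,2 to give (3E,6E,9R,10E)-5-ethenyl-7,9-diethyltrideca-3,6,10-trien-5-ol F4. n-BuLi then ClCO2Me converts it into (3E,6E,9R,10E)-5-ethenyl-7,9-diethyltrideca-3,6,10-trien-5-yl methyl carbonate F5. Palladium-catalysed allylic silylation (Pd2(dba)3, Me3Si–SiMe3, DMF, rt) delivers silicon to the unsubstituted vinyl terminus of the allyl complex and should give 15.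

Third, step 11. Site selectivity may be lost, with diimide also saturating the C11=C12 alkene. The fallback sets out from 20 and comes back at 21. It replaces hydrogen transfer from diimide by sterically governed catalytic hydrogenation (H2, 1 atm, RhCl(PPh3)3 5 mol %, benzene, rt), which binds the monosubstituted vinyl group far more readily than the internal alkenes and is expected to leave the dialkyl peroxide intact at room temperature. It makes no new compound (F0).

**Further compounds**

F1 | step 10 | methyl 3-methoxy-3-(triethylsilylperoxy)propanoate | COC(=O)CC(OC)OO[Si](CC)(CC)CC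
F2 | step 10 | methyl (3R,4R,7E,10R,11E)-6-ethenyl-4,8,10-triethyl-3-(triethylsilylperoxy)tetradeca-5,7,11-trienoate | C=CC(/C=C(/C[C@@H](CC)/C=C/CC)CC)=C[C@@H](CC)[C@@H](CC(=O)OC)OO[Si](CC)(CC)CC
F3 | step 10 | methyl 2-[5-(acetoxymercurio)-6-[(1E,4R,5E)-2,4-diethylocta-1,5-dien-1-yl]-6-ethenyl-4-ethyl-1,2-dioxan-3-yl]acetate (C3, C4 and C6 as in 20) | CC/C=C/[C@H](CC)C/C(=C/[C@]1(C=C)C([Hg]OC(C)=O)[C@@H](CC)[C@@H](CC(=O)OC)OO1)CC
F4 | step 8 | (3E,6E,9R,10E)-5-ethenyl-7,9-diethyltrideca-3,6,10-trien-5-ol | C=CC(O)(/C=C/CC)/C=C(/C[C@@H](CC)/C=C/CC)CC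
F5 | step 8 | (3E,6E,9R,10E)-5-ethenyl-7,9-diethyltrideca-3,6,10-trien-5-yl methyl carbonate | C=CC(OC(=O)OC)(/C=C/CC)/C=C(/C[C@@H](CC)/C=C/CC)CC
F0 | step 11 | none | none
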